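The flavone is cut at C3–C4. Because C4 sits on C4a of ring A, whose two ortho carbons C5 and C8a both carry oxygen, the ring-A half can be a symmetric, dimerization-resistant 2,6-dialkoxy-3,4,5-trimethoxybenzonitrile oxide. Its (3+2) cycloaddition to the ring-B arylacetylene forms C3–C4 and a temporary O–C2 bond in one operation, storing C2–C3–C4 of ring C as a 3,5-diarylisoxazole. The dipole carries acid-labile MOM ethers and the alkyne benzyl ethers, so that after N–O cleavage only ring-A phenols are free when the pyranone closes; the 2'-oxygen of ring B, which could otherwise attack C4, is unmasked last.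

Key step: step 10

Remark: ring-A oxygens are carried as MOM ethers and ring-B oxygens as benzyl ethers (orthogonal groups), at the cost of one extra final step; the oxime is drawn as the E isomer, and its geometry has no consequence for the route.

Step 1
Reactants: 1 1,2,3-trimethoxybenzene
Product: 2 1,5-dibromo-2,3,4-trimethoxybenzene
Conditions: NBS (2.1 equiv), MeCN, 0 °C to rt
Reagents that add atoms: N-bromosuccinimide, O=C1CCC(=O)N1Br
Why: Electrophilic aromatic bromination should place the first bromine at C4 and the second at C6, the two positions ortho/para to the outer, ring-conjugated methoxy groups, whereas C5 is activated only by the twisted central methoxy group.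

Step 2
Reactants: 2 1,5-dibromo-2,3,4-trimethoxybenzene
Product: 4 4,5,6-trimethoxybenzene-1,3-diol, via diboronate 3 (not isolated)
Conditions: B2pin2 (2.5 equiv), Pd(dppf)Cl2 (cat.), KOAc, dioxane, 90 °C; then 30% H2O2, aq. NaOH, 0 °C to rt; aq. HCl
Reagents that add atoms: hydrogen peroxide, OO
Why: Double Miyaura borylation of the two aryl bromides followed by oxidation of both C–B bonds with alkaline peroxide in the same flask (borylation–oxidation) should deliver the symmetric resorcinol.

Step 3
Reactants: 4 4,5,6-trimethoxybenzene-1,3-diol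
Product: 5 1,5-bis(methoxymethoxy)-2,3,4-trimethoxybenzene
Conditions: NaH (2.4 equiv), DMF, 0 °C; MOMCl (2.4 equiv), 0 °C to rt
Reagents that add atoms: chloromethyl methyl ether, COCCl
Why: Williamson-type O-alkylation of the bis-phenoxide should protect both phenols as MOM acetals, which later direct the lithiation and are removed by dilute acid.

Step 4
Reactants: 5 1,5-bis(methoxymethoxy)-2,3,4-trimethoxybenzene
Product: 7 2,6-bis(methoxymethoxy)-3,4,5-trimethoxybenzaldehyde, via aryllithium 6 (not isolated)
Conditions: n-BuLi (1.2 equiv), TMEDA, THF, −78 to 0 °C; DMF, −78 °C to rt; H2O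
Reagents that add atoms: N,N-dimethylformamide, CN(C)C=O
Why: Directed ortho-metalation should occur at the only aromatic C–H, which lies between two lithium-chelating OMOM groups, and quenching the aryllithium with DMF (Bouveault-type formylation) should give the aldehyde.

Step 5
Reactants: 7 2,6-bis(methoxymethoxy)-3,4,5-trimethoxybenzaldehyde
Product: 8 (E)-2,6-bis(methoxymethoxy)-3,4,5-trimethoxybenzaldehyde oxime
Conditions: NH2OH·HCl, NaOAc, EtOH/H2O, 50 °C
Reagents that add atoms: hydroxylamine hydrochloride, NO.Cl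
Why: Oxime condensation under acetate buffering, which spares the MOM acetals, should give the aldoxime as the thermodynamically preferred E isomer.

Step 6
Reactants: 8 (E)-2,6-bis(methoxymethoxy)-3,4,5-trimethoxybenzaldehyde oxime
Product: 10 2,6-bis(methoxymethoxy)-3,4,5-trimethoxybenzonitrile oxide, via hydroximoyl chloride 9 (not isolated)
Conditions: NCS (1.05 equiv), DMF, rt; then Et3N (1.1 equiv), Et2O, 0 °C
Reagents that add atoms: none
Why: Chlorination of the oxime carbon followed by base-induced 1,3-dehydrochlorination is the standard entry to nitrile oxides, and here the ring has no C–H left to chlorinate while the two ortho OMOM groups shield the dipole from furoxan dimerization, so it should be isolable.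

Step 7
Reactants: 11 methoxyhydroquinone (2-methoxybenzene-1,4-diol)
Product: 12 1,4-bis(benzyloxy)-2-methoxybenzene
Conditions: BnBr (2.2 equiv), K2CO3, DMF, 60 °C, under N2
Reagents that add atoms: benzyl bromide, BrCc1ccccc1
Why: Williamson ether synthesis on both phenols, run under nitrogen because the hydroquinone is air-sensitive in base, should give the bis-benzyl ether.

Step 8
Reactants: 12 1,4-bis(benzyloxy)-2-methoxybenzene
Product: 14 2,5-bis(benzyloxy)-4-methoxybenzaldehyde, via iminium chloride 13 (not isolated)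
Conditions: POCl3, DMF, 0 to 70 °C; then H2O, 50 °C
Reagents that add atoms: N,N-dimethylformamide, CN(C)C=O; water, O
Why: Vilsmeier–Haack formylation should occur at the position para to the methoxy group and ortho to a benzyloxy group, as is usual for 1,2,4-trialkoxybenzenes, and hydrolysis of the iminium salt releases the aldehyde.

Step 9
Reactants: 14 2,5-bis(benzyloxy)-4-methoxybenzaldehyde
Product: 15 1,4-bis(benzyloxy)-2-ethynyl-5-methoxybenzene
Conditions: dimethyl (1-diazo-2-oxopropyl)phosphonate (1.3 equiv), K2CO3, MeOH/THF, rt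
Reagents that add atoms: dimethyl (1-diazo-2-oxopropyl)phosphonate, CC(=O)C(=[N+]=[N-])P(=O)(OC)OC
Why: The Ohira–Bestmann variant of the Seyferth–Gilbert homologation converts aryl aldehydes into terminal alkynes under mild carbonate conditions that leave benzyl ethers untouched.

Step 10
Reactants: 10 2,6-bis(methoxymethoxy)-3,4,5-trimethoxybenzonitrile oxide; 15 1,4-bis(benzyloxy)-2-ethynyl-5-methoxybenzene
Product: 16 5-[2,5-bis(benzyloxy)-4-methoxyphenyl]-3-[2,6-bis(methoxymethoxy)-3,4,5-trimethoxyphenyl]-1,2-oxazole
Conditions: 10 (1.2 equiv), 15 (1.0 equiv), toluene, 80 °C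
Reagents that add atoms: none
Why: The nitrile oxide and the alkyne should combine in a concerted, asynchronous Huisgen 1,3-dipolar (3+2) cycloaddition in which the dipole carbon bonds to the terminal alkyne carbon (the future C3–C4 bond) and the dipole oxygen to the aryl-bearing alkyne carbon (the future C2), giving the aromatic isoxazole directly. The closest known reaction type is the thermal addition of isolable 2,6-disubstituted aryl nitrile oxides to arylacetylenes. The five-membered ring closes in one pericyclic event through a six-electron transition state that forms both sigma bonds together, so no separate Baldwin-type cyclization is involved. No stereocentre is created. The step needs regioselectivity for the 3,5- over the 3,4-diarylisoxazole, which the terminal alkyne secures because only its unsubstituted carbon can approach the dipole carbon flanked by two ortho OMOM groups, reinforced by the polarization of the electron-rich arylacetylene. It also needs a dipole that survives a slow addition, which the two ortho oxygens of ring A provide by blocking dimerization.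

Step 11
Reactants: 16 5-[2,5-bis(benzyloxy)-4-methoxyphenyl]-3-[2,6-bis(methoxymethoxy)-3,4,5-trimethoxyphenyl]-1,2-oxazole
Product: 17 (Z)-3-amino-1-[2,5-bis(benzyloxy)-4-methoxyphenyl]-3-[2,6-bis(methoxymethoxy)-3,4,5-trimethoxyphenyl]prop-2-en-1-one
Conditions: Mo(CO)6 (1.0 equiv), MeCN/H2O, 80 °C
Reagents that add atoms: none
Why: Reductive N–O cleavage of isoxazoles with Mo(CO)6 in wet acetonitrile should give the β-amino enone, held in the Z form by an N–H···O=C hydrogen bond, without touching benzyl or MOM ethers.

Step 12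
Reactants: 17 (Z)-3-amino-1-[2,5-bis(benzyloxy)-4-methoxyphenyl]-3-[2,6-bis(methoxymethoxy)-3,4,5-trimethoxyphenyl]prop-2-en-1-one
Product: 20 2-[2,5-bis(benzyloxy)-4-methoxyphenyl]-5-hydroxy-6,7,8-trimethoxy-4H-chromen-4-one, via diphenol enaminone 18 (not isolated), via diketone 19 (not isolated)
Conditions: 3 M aq. HCl, MeOH/THF, 60 °C
Reagents that add atoms: water, O
Why: Acid hydrolysis should remove both MOM acetals and convert the enaminone into the 1,3-diketone, after which either of the two equivalent ring-A phenols adds 6-exo-trig to the C2 carbonyl and water is lost (flavone cyclodehydration), the still benzylated 2'-oxygen leaving no other mode of closure.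

Step 13
Reactants: 20 2-[2,5-bis(benzyloxy)-4-methoxyphenyl]-5-hydroxy-6,7,8-trimethoxy-4H-chromen-4-one
Product: 21 2-(2,5-dihydroxy-4-methoxyphenyl)-5-hydroxy-6,7,8-trimethoxy-4H-chromen-4-one (target)
Conditions: H2 (1 atm), 10% Pd/C, EtOAc/MeOH, rt; work-up under argon
Reagents that add atoms: none
Why: Catalytic hydrogenolysis should cleave both aryl benzyl ethers under neutral conditions that leave the chromone double bond and the methyl ethers intact, and the hydroquinone product is kept from air.

Compound list
1 | 1,2,3-trimethoxybenzene | COc1cccc(OC)c1OC | starting material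
2 | 1,5-dibromo-2,3,4-trimethoxybenzene | COc1c(Br)cc(Br)c(OC)c1OC | intermediate
3 | 2,2'-(4,5,6-trimethoxy-1,3-phenylene)bis(4,4,5,5-tetramethyl-1,3,2-dioxaborolane) | COc1c(B2OC(C)(C)C(C)(C)O2)cc(B2OC(C)(C)C(C)(C)O2)c(OC)c1OC | intermediate
4 | 4,5,6-trimethoxybenzene-1,3-diol | COc1c(O)cc(O)c(OC)c1OC | intermediate
5 | 1,5-bis(methoxymethoxy)-2,3,4-trimethoxybenzene | COCOc1cc(OCOC)c(OC)c(OC)c1OC | intermediate
6 | [2,6-bis(methoxymethoxy)-3,4,5-trimethoxyphenyl]lithium | [Li]c1c(OCOC)c(OC)c(OC)c(OC)c1OCOC | intermediate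
7 | 2,6-bis(methoxymethoxy)-3,4,5-trimethoxybenzaldehyde | O=Cc1c(OCOC)c(OC)c(OC)c(OC)c1OCOC | intermediate
8 | (E)-2,6-bis(methoxymethoxy)-3,4,5-trimethoxybenzaldehyde oxime | O/N=C/c1c(OCOC)c(OC)c(OC)c(OC)c1OCOC | intermediate
9 | (Z)-N-hydroxy-2,6-bis(methoxymethoxy)-3,4,5-trimethoxybenzenecarboximidoyl chloride | O/N=C(\Cl)c1c(OCOC)c(OC)c(OC)c(OC)c1OCOC | intermediate
10 | 2,6-bis(methoxymethoxy)-3,4,5-trimethoxybenzonitrile oxide | [O-][N+]#Cc1c(OCOC)c(OC)c(OC)c(OC)c1OCOC | intermediate
11 | methoxyhydroquinone (2-methoxybenzene-1,4-diol) | COc1cc(O)ccc1O | starting material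
12 | 1,4-bis(benzyloxy)-2-methoxybenzene | COc1cc(OCc2ccccc2)ccc1OCc1ccccc1 | intermediate
13 | N-{[2,5-bis(benzyloxy)-4-methoxyphenyl]methylidene}-N-methylmethanaminium chloride | COc1cc(OCc2ccccc2)c(C=[N+](C)C)cc1OCc1ccccc1.[Cl-] | intermediate
14 | 2,5-bis(benzyloxy)-4-methoxybenzaldehyde | COc1cc(OCc2ccccc2)c(C=O)cc1OCc1ccccc1 | intermediate
15 | 1,4-bis(benzyloxy)-2-ethynyl-5-methoxybenzene | C#Cc1cc(OCc2ccccc2)c(OC)cc1OCc1ccccc1 | intermediate
16 | 5-[2,5-bis(benzyloxy)-4-methoxyphenyl]-3-[2,6-bis(methoxymethoxy)-3,4,5-trimethoxyphenyl]-1,2-oxazole | COCOc1c(-c2cc(-c3cc(OCc4ccccc4)c(OC)cc3OCc3ccccc3)on2)c(OCOC)c(OC)c(OC)c1OC | intermediate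
17 | (Z)-3-amino-1-[2,5-bis(benzyloxy)-4-methoxyphenyl]-3-[2,6-bis(methoxymethoxy)-3,4,5-trimethoxyphenyl]prop-2-en-1-one | N/C(=C\C(=O)c1cc(OCc2ccccc2)c(OC)cc1OCc1ccccc1)c1c(OCOC)c(OC)c(OC)c(OC)c1OCOC | intermediate
18 | (Z)-3-amino-1-[2,5-bis(benzyloxy)-4-methoxyphenyl]-3-(2,6-dihydroxy-3,4,5-trimethoxyphenyl)prop-2-en-1-one | N/C(=C\C(=O)c1cc(OCc2ccccc2)c(OC)cc1OCc1ccccc1)c1c(O)c(OC)c(OC)c(OC)c1O | intermediate
19 | 1-[2,5-bis(benzyloxy)-4-methoxyphenyl]-3-(2,6-dihydroxy-3,4,5-trimethoxyphenyl)propane-1,3-dione | O=C(CC(=O)c1c(O)c(OC)c(OC)c(OC)c1O)c1cc(OCc2ccccc2)c(OC)cc1OCc1ccccc1 | intermediate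
20 | 2-[2,5-bis(benzyloxy)-4-methoxyphenyl]-5-hydroxy-6,7,8-trimethoxy-4H-chromen-4-one | COc1cc(OCc2ccccc2)c(-c2cc(=O)c3c(O)c(OC)c(OC)c(OC)c3o2)cc1OCc1ccccc1 | intermediate
21 | 2-(2,5-dihydroxy-4-methoxyphenyl)-5-hydroxy-6,7,8-trimethoxy-4H-chromen-4-one | COc1cc(O)c(-c2cc(=O)c3c(O)c(OC)c(OC)c(OC)c3o2)cc1O | target

Total step count: 13.
Longest linear sequence: 10 steps (steps 1–6, then 10–13); the ring-B branch (steps 7–9) joins at step 10.

Steps most likely to fail

Step 10. The hindered dipole may add so slowly that, on prolonged heating, it rearranges to the aryl isocyanate or is consumed by adventitious water before the cycloaddition is complete, and some 3,4-regioisomer may form. The fallback sets out from 7 and 15 and comes back at 20; it makes the same C3–C4 bond by polar addition and skips the isoxazole. Alkyne 15 is deprotonated with n-BuLi in THF at −78 °C and added to aldehyde 7 to give racemic 3-[2,5-bis(benzyloxy)-4-methoxyphenyl]-1-[2,6-bis(methoxymethoxy)-3,4,5-trimethoxyphenyl]prop-2-yn-1-ol F1. Oxidation with MnO2 in CH2Cl2 should give 3-[2,5-bis(benzyloxy)-4-methoxyphenyl]-1-[2,6-bis(methoxymethoxy)-3,4,5-trimethoxyphenyl]prop-2-yn-1-one F2. Aqueous HCl in MeOH/THF at room temperature removes the MOM groups to give 3-[2,5-bis(benzyloxy)-4-methoxyphenyl]-1-(2,6-dihydroxy-3,4,5-trimethoxyphenyl)prop-2-yn-1-one F3. Et2NH in EtOH then closes ring C by amine-mediated 6-endo addition of a ring-A phenol to the ynone (through the β-amino enone, which suppresses the 5-exo aurone pathway), giving flavone 20.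

Step 2. The second borylation may stay incomplete or protodeboronation may intervene, leaving mono-oxygenated material, and the electron-rich resorcinol may be over-oxidized by alkaline peroxide. The fallback sets out from 2 and comes back at 5; it replaces the catalytic double borylation by lithium–halogen exchange, one bromine at a time. n-BuLi (1 equiv, THF, −78 °C), then B(OMe)3, then H2O2/AcOH should give 5-bromo-2,3,4-trimethoxyphenol F4. NaH/MOMCl gives 1-bromo-5-(methoxymethoxy)-2,3,4-trimethoxybenzene F5. A second exchange, borate trapping and oxidation gives 5-(methoxymethoxy)-2,3,4-trimethoxyphenol F6, and a second MOM protection gives 5.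

Step 12. The cascade may stall at the diketone, forcing conditions may start to cleave the benzyl ethers, and formaldehyde released next to the nucleophilic enaminone may cause hydroxymethylation. The fallback sets out from 16 and comes back at 20; it separates deprotection from ring closure. The MOM groups are removed with HCl in MeOH at room temperature while the three-carbon unit is still locked in the acid-stable isoxazole, giving 2-{5-[2,5-bis(benzyloxy)-4-methoxyphenyl]-1,2-oxazol-3-yl}-4,5,6-trimethoxybenzene-1,3-diol F7, from which formaldehyde is washed out. Mo(CO)6 in wet MeCN then opens the ring to the diphenol enaminone 18, which is isolated and cyclized on its own with dilute HCl in EtOH at 60 °C to 20.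

Further compounds
F1 | step 10 | 3-[2,5-bis(benzyloxy)-4-methoxyphenyl]-1-[2,6-bis(methoxymethoxy)-3,4,5-trimethoxyphenyl]prop-2-yn-1-ol (racemic) | OC(C#Cc1cc(OCc2ccccc2)c(OC)cc1OCc1ccccc1)c1c(OCOC)c(OC)c(OC)c(OC)c1OCOC
F2 | step 10 | 3-[2,5-bis(benzyloxy)-4-methoxyphenyl]-1-[2,6-bis(methoxymethoxy)-3,4,5-trimethoxyphenyl]prop-2-yn-1-one | O=C(C#Cc1cc(OCc2ccccc2)c(OC)cc1OCc1ccccc1)c1c(OCOC)c(OC)c(OC)c(OC)c1OCOC
F3 | step 10 | 3-[2,5-bis(benzyloxy)-4-methoxyphenyl]-1-(2,6-dihydroxy-3,4,5-trimethoxyphenyl)prop-2-yn-1-one | O=C(C#Cc1cc(OCc2ccccc2)c(OC)cc1OCc1ccccc1)c1c(O)c(OC)c(OC)c(OC)c1O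
F4 | step 2 | 5-bromo-2,3,4-trimethoxyphenol | COc1c(O)cc(Br)c(OC)c1OC
F5 | step 2 | 1-bromo-5-(methoxymethoxy)-2,3,4-trimethoxybenzene | COCOc1cc(Br)c(OC)c(OC)c1OC
F6 | step 2 | 5-(methoxymethoxy)-2,3,4-trimethoxyphenol | COCOc1cc(O)c(OC)c(OC)c1OC
F7 | step 12 | 2-{5-[2,5-bis(benzyloxy)-4-methoxyphenyl]-1,2-oxazol-3-yl}-4,5,6-trimethoxybenzene-1,3-diol | COc1c(O)c(-c2cc(-c3cc(OCc4ccccc4)c(OC)cc3OCc3ccccc3)on2)c(O)c(OC)c1OC
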